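**Plan**

1. Retrosynthesis: in each of the two (Z)-butylidene butenolides the ring-carbon–C(=O) bond and the lactone O–C(ylidene) bond are cut (four bonds, two CO2). This leaves a bis-electrophile: a bicyclo[2.2.2]octene with Br on C2 and pent-1-ynyl on C3, fused to a cyclohexene with OTf on C5 and pent-1-ynyl on C6.
2. Enabling feature: on both ring double bonds (C2=C3 of the bicyclooctene, C5=C6 of the outer ring) the carbon that will carry C=O and the carbon that will carry the ylidene are cis neighbours locked in a ring. A carboxylate made at C–X therefore lies within reach of the alkyne and can only close 5-exo-dig.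
3. The core is cut at C1–C8a and C4–C4a: intramolecular Diels–Alder reaction of a masked o-benzoquinone (from 5-bromo-4-pentynylguaiacol) whose ketal oxygen is tethered to (R)-cyclohex-2-enol. Tether and ketal are removed afterwards with SmI2.
4. Forward: arene → dienone → one [4+2] builds the bicyclooctene, the cis-fused outer ring and a temporary tetrahydrofuran → tether opening, carbinol, ketone → 2-alkynyl enol triflate on the outer ring → both butenolide rings from CO2 → desilylation.
5. Stereochemistry: the carbinol carbon of (R)-cyclohex-2-enol (later a ketone) fixes C1, C4, C4a and C8a through the tether. C9 is set by hydride delivered from the freed tether hydroxyl. Both Z alkenes come from anti oxymetalation.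

Key step: step 12

Remark on locants: names use the 1,4-ethanonaphthalene skeleton as defined here: C1 and C4 bridgeheads, C2=C3 the alkene bridge (C2 on C1), C9 (on C1) and C10 (on C4) the two-carbon bridge, C4a (on C4) and C8a (on C1) the ring-fusion carbons, C5 (on C4a) to C8 (on C8a) the outer ring.

Remark on the chemistry (assumption): (R)-cyclohex-2-en-1-ol is taken as a purchasable building block; otherwise it is one step from cyclohexene oxide by catalytic enantioselective lithium-amide rearrangement.

**Route**

Step 1
Reactants: 1 5-bromo-2-methoxyphenol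
Product: 2 5-bromo-4-iodo-2-methoxyphenol
Conditions: NIS (1.05 equiv), TsOH·H2O (10 mol %), MeCN, 0 °C to rt
Reagents that add atoms: N-iodosuccinimide, O=C1CCC(=O)N1I
Why: Electrophilic aromatic iodination, in which the hydroxyl is the strongest director and its para position (C4) is the open activated site, the remaining ortho position being squeezed between OH and Br, so iodine should enter para to OH next to the bromine.

Step 2
Reactants: 2 5-bromo-4-iodo-2-methoxyphenol; 3 pent-1-yne
Product: 4 5-bromo-2-methoxy-4-(pent-1-yn-1-yl)phenol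
Conditions: Pd(PPh3)2Cl2 (2 mol %), CuI (4 mol %), Et3N, THF, rt
Reagents that add atoms: none
Why: Sonogashira coupling, in which oxidative addition into the aryl C–I bond is far faster than into C–Br at room temperature, so only iodine should be exchanged for the pentynyl group.

Step 3
Reactants: 4 5-bromo-2-methoxy-4-(pent-1-yn-1-yl)phenol; 5 (R)-cyclohex-2-en-1-ol
Product: 7 oxygen-bridged cycloadduct (5R; C5–O–C10 bridge; 9-ketone), via mixed-ketal masked o-benzoquinone 6 (not isolated)
Conditions: PhI(OAc)2 (1.2 equiv), 5 (4 equiv, excess recovered), CH2Cl2, 0 °C to rt; then CSA (5 mol %), toluene, 80 °C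
Reagents that add atoms: none
Why: Oxidative dearomatisation of a 2-methoxyphenol to a masked o-benzoquinone followed by intramolecular Diels–Alder reaction: the methoxy-stabilised ortho carbon takes up the allylic alcohol, the one-atom tether then allows only the fused adduct in which the outer ring lies on the side of the ketal bridge and is cis to the tether oxygen, so the (R) carbinol centre sets C1, C4, C4a and C8a; only the ketal epimer that can reach this geometry cyclises, and acid-mediated ketal exchange with the excess alcohol should recycle the other.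

Step 4
Reactants: 7 oxygen-bridged cycloadduct
Product: 8 (5R)-2-bromo-5-hydroxy-3-(pent-1-yn-1-yl)-octahydro-1,4-ethanonaphthalen-9-one
Conditions: SmI2 (5 equiv), THF/MeOH (10:1), −78 °C to 0 °C
Reagents that add atoms: none
Why: Samarium diiodide reduction of an α,α-dialkoxy ketone, in which ketyl formation and β-expulsion of alkoxide occur twice, removing methoxide and opening the tetrahydrofuran so that C10 becomes CH2 and the tether oxygen the C5 hydroxyl; the alkenyl bromide and the alkyne are inert without HMPA and no remaining stereocentre is touched.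

Step 5
Reactants: 8 hydroxy ketone
Product: 9 (5R,9S)-diol with 9-OH on the side of the C2=C3 bridge
Conditions: Me4NBH(OAc)3 (5 equiv), MeCN/AcOH (1:1), −20 °C to rt
Reagents that add atoms: none
Why: Hydroxyl-directed (Saksena–Evans) reduction: the C5 hydroxyl, which sits under the C9–C10 bridge on the face of the ketone that the outer ring shields, exchanges onto boron and should deliver hydride internally to that inner face, so the new hydroxyl emerges on the open face, syn to C2=C3.

Step 6
Reactants: 9 diol
Product: 10 9-O-tert-butyldimethylsilyl ether with free 5-OH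
Conditions: TBSCl (1.1 equiv), imidazole, DMF, 0 °C
Reagents that add atoms: tert-butyldimethylsilyl chloride, CC(C)(C)[Si](C)(C)Cl
Why: Silylation under steric control, in which the C9 hydroxyl on the convex face should react well before the C5 hydroxyl buried in the pocket between the outer ring and the C9–C10 bridge.

Step 7
Reactants: 10 mono-silyl ether
Product: 11 5-ketone
Conditions: Dess–Martin periodinane, NaHCO3, CH2Cl2, rt
Reagents that add atoms: none
Why: Dess–Martin oxidation of the remaining secondary alcohol under neutral conditions; the adjacent C4a centre is not at risk because a trans-fused ring on the eclipsed bicyclooctane bridge would be strongly strained.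

Step 8
Reactants: 11 5-ketone
Product: 13 C6=C7 enone, via lithium enolate 12 (not isolated)
Conditions: LDA (1.1 equiv), THF, −78 °C; then PhS(Cl)=NtBu (1.2 equiv), −78 °C
Reagents that add atoms: none
Why: Mukaiyama dehydrogenation: kinetic deprotonation occurs at the C6 methylene (C4a–H is tertiary and buried), the enolate is sulfenylated at carbon by the sulfinimidoyl chloride and syn elimination should give the C6=C7 enone.

Step 9
Reactants: 13 enone
Product: 14 6-iodo enone
Conditions: I2 (2 equiv), pyridine/CH2Cl2 (1:1), 0 °C to rt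
Reagents that add atoms: iodine, II
Why: Johnson α-iodination of an enone (conjugate addition of pyridine, iodination of the enolate, elimination), to which the isolated tetrasubstituted bromoalkene and the internal alkyne should be inert.

Step 10
Reactants: 14 6-iodo enone; 3 pent-1-yne
Product: 15 6-(pent-1-yn-1-yl) enone
Conditions: Pd(PPh3)2Cl2 (5 mol %), CuI (10 mol %), iPr2NH, THF, 0 °C
Reagents that add atoms: none
Why: Sonogashira coupling at the very reactive α-iodoenone C–I bond at 0 °C, which should leave the hindered alkenyl bromide on C2 untouched.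

Step 11
Reactants: 15 alkynyl enone
Product: 17 C5 enol triflate (C5=C6) carrying pent-1-ynyl on C6 and the C2-bromide, via lithium enolate 16 (not isolated)
Conditions: L-Selectride (1.05 equiv), THF, −78 °C; then PhNTf2 (1.2 equiv), −78 °C to 0 °C
Reagents that add atoms: N-phenylbis(trifluoromethanesulfonimide), O=S(=O)(N(c1ccccc1)S(=O)(=O)C(F)(F)F)C(F)(F)F
Why: Reductive enol triflation: conjugate hydride addition to the β-unsubstituted enone gives the C5–C6 enolate regiospecifically and O-sulfonylation fixes the triflate on C5, cis to the alkyne on C6.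

Step 12
Reactants: 17 bromide/triflate bis-electrophile
Product: 19 bis-butenolide 9-O-silyl ether, via manganese(II) dicarboxylate 18 (not isolated)
Conditions: NiBr2·glyme (20 mol %), neocuproine (40 mol %), Mn (6 equiv), Et4NI (1 equiv), CO2 (1 atm), DMA, 25 °C; then filtered from Mn under Ar, AcOH (4 equiv), AgOTf (20 mol %), 25 °C, dark
Reagents that add atoms: carbon dioxide, O=C=O
Why: Proposed new method: Ni(0), formed from NiBr2 and Mn, inserts into the C2–Br and the C5–OTf bond, Mn reduces each alkenylnickel(II) to alkenylnickel(I), which adds to CO2, and the carboxylates are released as the manganese(II) salt 18; Ag(I) then π-activates each neighbouring alkyne, the carboxylate oxygen adds anti to the nearer alkyne carbon and acetic acid cleaves the C–Ag bond. The closest known reactions are the Ni-catalysed reductive carboxylation of alkenyl and aryl halides and triflates with CO2 and Mn, and the Ag(I)-catalysed lactonisation of (Z)-2-en-4-ynoic and 2-alkynylbenzoic acids to (Z)-ylidene butenolides; new is their twofold merger in one flask on a substrate with a bromide, a triflate and two alkynes. Each butenolide ring closes 5-exo-dig through oxygen, the two C–C bonds to CO2 being intermolecular. No stereocentre is formed; both exocyclic double bonds should be Z because anti oxyargentation and protodemetalation with retention place the propyl group cis to the ring oxygen. The step needs site control of carboxylation, fixed by the positions of Br and OTf, and 5-exo over 6-endo closure, which Ag(I) favours with alkyl alkynes and which the ring double bonds C2=C3 and C5=C6 support by locking carboxylate and alkyne cis; the absence of a proton or hydride source in the nickel stage should suppress hydrodehalogenation and alkyne hydrocarboxylation, and the silyl ether keeps the C9 oxygen, which lies next to the C2 carboxylate, out of play.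

Step 13
Reactants: 19 bis-butenolide silyl ether
Product: 20 target CNP0289078.1
Conditions: HF·pyridine, pyridine, THF, 0 °C to rt
Reagents that add atoms: none
Why: Fluoride-mediated desilylation under buffered, non-basic conditions, which should free the C9 alcohol without opening or isomerising the nucleophile-sensitive enol lactones and without touching a stereocentre.

**Compound list**

1 | 5-bromo-2-methoxyphenol | COc1ccc(Br)cc1O | starting material
2 | 5-bromo-4-iodo-2-methoxyphenol | COc1cc(I)c(Br)cc1O | intermediate
3 | pent-1-yne | C#CCCC | starting material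
4 | 5-bromo-2-methoxy-4-(pent-1-yn-1-yl)phenol | COc1cc(C#CCCC)c(Br)cc1O | intermediate
5 | (R)-cyclohex-2-en-1-ol | O[C@@H]1CCCC=C1 | starting material
6 | 3-bromo-6-[(1R)-cyclohex-2-en-1-yloxy]-6-methoxy-4-(pent-1-yn-1-yl)cyclohexa-2,4-dien-1-one (both C6 epimers) | CCCC#CC1=CC(OC)(O[C@@H]2CCCC=C2)C(=O)C=C1Br | intermediate (not isolated)
7 | (5R)-2-bromo-10-methoxy-3-(pent-1-yn-1-yl)-5,10-epoxy-1,4,4a,5,6,7,8,8a-octahydro-1,4-ethanonaphthalen-9-one; O bridge C5–O–C10, outer ring cis-fused on the side of the C9–C10 bridge | CCCC#CC1=C(Br)[C@H]2C(=O)[C@]3(OC)O[C@@H]4CCC[C@H]2[C@@H]4[C@H]13 | intermediate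
8 | (5R)-2-bromo-5-hydroxy-3-(pent-1-yn-1-yl)-1,4,4a,5,6,7,8,8a-octahydro-1,4-ethanonaphthalen-9-one; ring fusion as in 7 | CCCC#CC1=C(Br)[C@H]2C(=O)C[C@@H]1[C@@H]1[C@H](O)CCC[C@H]21 | intermediate
9 | (5R,9S)-2-bromo-3-(pent-1-yn-1-yl)-1,4,4a,5,6,7,8,8a-octahydro-1,4-ethanonaphthalene-5,9-diol; 9-OH syn to C2=C3 | CCCC#CC1=C(Br)[C@H]2[C@@H](O)C[C@@H]1[C@@H]1[C@H](O)CCC[C@H]21 | intermediate
10 | 9-O-tert-butyldimethylsilyl ether of 9 (5-OH free) | CCCC#CC1=C(Br)[C@H]2[C@@H](O[Si](C)(C)C(C)(C)C)C[C@@H]1[C@@H]1[C@H](O)CCC[C@H]21 | intermediate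
11 | 2-bromo-9-(tert-butyldimethylsilyloxy)-3-(pent-1-yn-1-yl)-octahydro-1,4-ethanonaphthalen-5-one; C1, C4, C4a, C8a, C9 as in 10 | CCCC#CC1=C(Br)[C@H]2[C@@H](O[Si](C)(C)C(C)(C)C)C[C@@H]1[C@@H]1C(=O)CCC[C@H]21 | intermediate
12 | lithium C5–C6 enolate of 11 | CCCC#CC1=C(Br)[C@H]2[C@@H](O[Si](C)(C)C(C)(C)C)C[C@@H]1[C@@H]1C(O[Li])=CCC[C@H]21 | intermediate (not isolated)
13 | C6=C7 enone of 11 (5-one) | CCCC#CC1=C(Br)[C@H]2[C@@H](O[Si](C)(C)C(C)(C)C)C[C@@H]1[C@@H]1C(=O)C=CC[C@H]21 | intermediate
14 | 6-iodo derivative of enone 13 | CCCC#CC1=C(Br)[C@H]2[C@@H](O[Si](C)(C)C(C)(C)C)C[C@@H]1[C@@H]1C(=O)C(I)=CC[C@H]21 | intermediate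
15 | 6-(pent-1-yn-1-yl) derivative of enone 13 | CCCC#CC1=C(Br)[C@H]2[C@@H](O[Si](C)(C)C(C)(C)C)C[C@@H]1[C@@H]1C(=O)C(C#CCCC)=CC[C@H]21 | intermediate
16 | lithium C5–C6 enolate from conjugate reduction of 15 | CCCC#CC1=C(Br)[C@H]2[C@@H](O[Si](C)(C)C(C)(C)C)C[C@@H]1[C@@H]1C(O[Li])=C(C#CCCC)CC[C@H]21 | intermediate (not isolated)
17 | 2-bromo-9-(tert-butyldimethylsilyloxy)-3,6-di(pent-1-yn-1-yl)-1,4,4a,7,8,8a-hexahydro-1,4-ethanonaphthalen-5-yl trifluoromethanesulfonate | CCCC#CC1=C(Br)[C@H]2[C@@H](O[Si](C)(C)C(C)(C)C)C[C@@H]1[C@@H]1C(OS(=O)(=O)C(F)(F)F)=C(C#CCCC)CC[C@H]21 | intermediate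
18 | manganese(II) 9-(tert-butyldimethylsilyloxy)-3,6-di(pent-1-yn-1-yl)-1,4,4a,7,8,8a-hexahydro-1,4-ethanonaphthalene-2,5-dicarboxylate | CCCC#CC1=C(C(=O)[O-])[C@H]2[C@@H](O[Si](C)(C)C(C)(C)C)C[C@@H]1[C@@H]1C(C(=O)[O-])=C(C#CCCC)CC[C@H]21.[Mn+2] | intermediate (not isolated)
19 | 9-O-tert-butyldimethylsilyl ether of the target | CCC/C=C1\OC(=O)C2=C1CC[C@@H]1[C@H]3C4=C(/C(=C/CCC)OC4=O)[C@H](C[C@@H]3O[Si](C)(C)C(C)(C)C)[C@H]21 | intermediate
20 | CNP0289078.1: (1S,4R,4aR,8aS,9S)-9-hydroxy-1,4-ethanonaphthalene core with two (Z)-butylidene butenolides (C=O carbons on C2 and C5, ylidene carbons on C3 and C6) | CCC/C=C1\OC(=O)C2=C1CC[C@@H]1[C@H]3C4=C(/C(=C/CCC)OC4=O)[C@H](C[C@@H]3O)[C@H]21 | target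

**Count and risks**

Total steps: 13. Longest linear sequence: 13 (from 1).

Steps most likely to fail:

Step 12 (Proposed new method). What may go wrong: protonation of the alkenylnickel species (hydrodehalogenation, loss of triflate), engagement of the alkynes by low-valent nickel, or carboxylation at only one of the two sites. The fallback uses known reactions and runs from 17 back to 19. Twofold Pd-catalysed methoxycarbonylation (Pd(OAc)2, dppf, CO 1 atm, MeOH, Et3N, DMF, 70 °C) should give the dimethyl 2,5-dicarboxylate F1. Mild saponification (LiOH, THF/H2O, rt) should give the 2,5-dicarboxylic acid F2. AgNO3 (10 mol %) in acetone at rt should then close both rings 5-exo-dig to 19.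

Step 3. What may go wrong: the alcohol competes poorly with acetate for the oxidised arene, the dienone dimerises before it cyclises, or the ketal epimer that cannot reach the fused transition state fails to equilibrate. The fallback runs from 4 back to 7. Oxidation in methanol (PhI(OAc)2, MeOH, 0 °C) should give the isolable dimethyl ketal 3-bromo-6,6-dimethoxy-4-(pent-1-yn-1-yl)cyclohexa-2,4-dien-1-one F3. Heating F3 with 5 (1.5 equiv) and PPTS in toluene over 4 Å sieves (90 °C) should exchange one methoxy group under thermodynamic control; the ketal epimers interconvert through the oxocarbenium ion and the matched one cyclises to 7.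

Step 5. What may go wrong: external hydride addition from the open face outruns internal delivery (poor facial selectivity), or the hydroxy ketone is tied up as its bridged hemiketal and reacts sluggishly. The fallback runs from 8 back to 9 and uses inversion instead of delivery. Acetylation (Ac2O, pyridine, DMAP) should give the 5-acetate F4. NaBH4 (MeOH, 0 °C) should attack the open face and give the 9-epimeric alcohol F5. Mitsunobu inversion (4-nitrobenzoic acid, PPh3, DIAD, THF) should give the 9-(4-nitrobenzoate) F6 with the oxygen on the open face. Methanolysis of both esters (K2CO3, MeOH) should give 9.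

Further compounds

F1 | step 12 | dimethyl 9-(tert-butyldimethylsilyloxy)-3,6-di(pent-1-yn-1-yl)-1,4,4a,7,8,8a-hexahydro-1,4-ethanonaphthalene-2,5-dicarboxylate | CCCC#CC1=C(C(=O)OC)[C@H]2[C@@H](O[Si](C)(C)C(C)(C)C)C[C@@H]1[C@@H]1C(C(=O)OC)=C(C#CCCC)CC[C@H]21
F2 | step 12 | 9-(tert-butyldimethylsilyloxy)-3,6-di(pent-1-yn-1-yl)-1,4,4a,7,8,8a-hexahydro-1,4-ethanonaphthalene-2,5-dicarboxylic acid | CCCC#CC1=C(C(=O)O)[C@H]2[C@@H](O[Si](C)(C)C(C)(C)C)C[C@@H]1[C@@H]1C(C(=O)O)=C(C#CCCC)CC[C@H]21
F3 | step 3 | 3-bromo-6,6-dimethoxy-4-(pent-1-yn-1-yl)cyclohexa-2,4-dien-1-one | CCCC#CC1=CC(OC)(OC)C(=O)C=C1Br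
F4 | step 5 | 5-O-acetate of hydroxy ketone 8 | CCCC#CC1=C(Br)[C@H]2C(=O)C[C@@H]1[C@@H]1[C@H](OC(C)=O)CCC[C@H]21
F5 | step 5 | 9-epi alcohol (9-OH on the side of the outer ring), 5-O-acetate | CCCC#CC1=C(Br)[C@H]2[C@H](O)C[C@@H]1[C@@H]1[C@H](OC(C)=O)CCC[C@H]21
F6 | step 5 | 9-(4-nitrobenzoate) with oxygen syn to C2=C3, 5-O-acetate | CCCC#CC1=C(Br)[C@H]2[C@@H](OC(=O)c3ccc(cc3)[N+](=O)[O-])C[C@@H]1[C@@H]1[C@H](OC(C)=O)CCC[C@H]21
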